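## The problem

The target is a coumarin whose benzo ring (ring A) is fully substituted: C5 carries a (2R,3S)-3-hydroxybutan-2-yl chain (C1'' benzylic, C2'' carbinol), C6 and C8 carry methyl groups and C7 a phenol, while C3 of the lactone (ring B) is bonded to C6' of a (2R)-2-methyl-2,3-dihydropyran-4-one (ring C). A synthesis has to place a branched chain between C4a and C6, join rings B and C through one sp2–sp2 bond, and close the lactone. Of the three stereocentres, the anti pair C1''/C2'' can be set one from the other, but C2' lies seven bonds away and needs its own enantiopure source. Ring C is a vinylogous ester that base or nucleophiles can open with loss of the C2' configuration. C4 is a Michael acceptor, the lactone is opened by alkoxide, the free phenol is easily oxidised, and the chain hydroxyl can reach C4 (or a formyl carbon in a precursor) through a six-membered ring unless it is masked. The enabling feature is that C8a bears only the ring oxygen. Without the O1–C8a bond, ring A derives from 4-hydroxy-3,5-dimethylbenzaldehyde (1), in which the future C5 and C8a are the two equivalent positions ortho to the formyl carbon (the future C4). One of them takes the chain, and the other stays as the C–H that an oxidative lactonisation of a (Z)-acrylic acid converts into the O1–C8a bond.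

## Retrosynthesis

**25 ⇐ 24.** The last cut removes the two acetyl groups of diacetate 24. Acyl protection is chosen over ethers because the ring must be electron-poor in the oxidative step and the chain oxygen must not add to C4. The forward step has to be a mild methanolysis that spares ring C.

**24 ⇐ 23.** The O1–C8a bond is cut, leading to the (Z)-acrylic acid 23. The neighbouring cuts (O1–C2, or C3–C4 together with O1–C2) would require a second oxygen ortho to the formyl carbon, which gives up the symmetry of 1 and forces two phenols to be told apart. Cutting O1–C8a leaves an open-chain acid and a ring with one free C–H. The forward reaction must deliver the carboxyl oxygen to C8a and not to the ipso carbon C4a, must oxidise the carboxylate ahead of the arene, and needs the aryl group cis to the carboxyl.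

**23 ⇐ 22 ⇐ 13 + 21.** The acid is traced to allyl ester 22, and the C3=C4 double bond is cut by a Knoevenagel disconnection into aldehyde 13 and pyranonylacetate 21. This is the most convergent cut, since each half carries its own stereochemistry. The free pyranonylacetic acid is a vinylogous β-keto acid and would decarboxylate, so an ester is condensed; the allyl ester can be released under neutral conditions in the presence of both acetates. The condensation has to place the aryl group cis to the ester. This is the expected thermodynamic outcome because it lets the pyranone stay coplanar with the new alkene.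

**21 ⇐ 18 ⇐ 15 + 16 (15 ⇐ 14).** Ring C is opened at O1'–C6' to the δ-oxygenated β-diketone 18, and the C4'–C5' bond is cut by a Claisen-type disconnection into silyl ether 15 and allyl acetoacetate 16, through dianion 17. C2' comes unchanged from the hydroxy ester 14, so no asymmetric step is needed for ring C. The forward acylation must avoid β-elimination of the silyloxy group, and the cyclodehydration must not break the C2'–O bond.

**13 ⇐ 12 ⇐ 11.** These are protecting-group changes only. The acetyl group on the phenol of 13 is removed to give 12, and the formyl group and phenol of 12 are masked as the dioxolane and methoxymethyl ether of 11. Both masks resist organolithium reagents and fall off together in acid, while the chain acetate stays.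

**11 ⇐ 10.** The C2''–O bond is cut with inversion (Mitsunobu). An epoxide with cis methyl groups would give the anti pattern directly, but it is meso and would need a reagent-controlled desymmetrisation. The C2-symmetric trans epoxide 8 gives one product whichever carbon is attacked, and the inversion that corrects the carbinol also installs the acetate needed later.

**10 ⇐ 7 + 8.** The C5–C1'' bond is cut to aryllithium 9 (from iodide 7) and epoxide 8. Anti opening sets C1'' as R. The forward step asks a doubly ortho-substituted aryllithium to attack a secondary carbon, so Lewis-acid assistance is needed.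

**7 ⇐ 6 ⇐ 2 ⇐ 1.** The acetal is removed to give 6, and the C–I bond is cut back to the methoxymethyl ether 2 of aldehyde 1. Iodine enters ortho to the formyl group by directed lithiation. Both ortho positions of 2 are equivalent, so there is no regiochemical question, and the position left over is the future C8a–H.

## Roads not taken

**Alternative 1:** Ring A is cut at C5–C6 and C4a–C8a. A [4+2] cycloaddition of 1-methoxy-2-methyl-1,3-bis(trimethylsilyloxy)penta-1,3-diene A1 with methyl (4R,5S)-5-(tert-butyldimethylsilyloxy)-4-methylhex-2-ynoate A2, followed by loss of methanol, would give the resorcylate methyl 2,4-dihydroxy-3,5-dimethyl-6-[(2R,3S)-3-(tert-butyldimethylsilyloxy)butan-2-yl]benzoate A3.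
- Merits: full regiocontrol of a hexasubstituted ring and, above all, the C8a oxygen is built in. After adjustment of A3 to a salicylaldehyde the lactone closes by a classical condensation in which alkene geometry does not matter. In this respect it is safer than the chosen plan.
- Weak points: the diene is substituted at both reacting termini and the ynoate β-carbon carries a branched chain, so the cycloaddition is congested. The propargylic stereocentre of A2 can isomerise through the allenoate. A2 needs its anti stereodiad built separately. After A3 the ester must be brought to the aldehyde level and two phenols differentiated.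
- Comparison: the chosen plan buys ring A, needs one directed metalation, and its fallback for the key step joins the same salicylaldehyde logic. Against this it has to accept a less precedented ring closure.

**Alternative 2:** Ring A is cut at C4a–C5. Mild base would turn the diketo-dioxinone 6-[(6S,7S)-7-(tert-butyldimethylsilyloxy)-4,6-dimethyl-3,5-dioxooctan-2-yl]-2,2-dimethyl-4H-1,3-dioxin-4-one A4 into its dienolate, and aldol closure with dehydration would give 7-hydroxy-2,2,6,8-tetramethyl-5-[(2R,3S)-3-(tert-butyldimethylsilyloxy)butan-2-yl]-4H-1,3-benzodioxin-4-one A5.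
- Merits: mild, regiospecific, and the salicylate comes out already masked with the C8a oxygen in place. On that point it equals Alternative 1 and beats the chosen plan.
- Weak points: the future benzylic centre of A4 is α to the ketone that is attacked and can epimerise under the enolising conditions of the key step. The attacked ketone is flanked by two branched carbons. The methylated diketo chain takes several acylation and methylation steps, and the adjustments after aromatisation are the same as for A3.
- Comparison: the chosen plan creates both chain stereocentres on carbons that cannot enolise and is shorter up to the coumarin.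

**Alternative 3:** The lactone carbonyl is inserted last by cutting C2–C3 and C2–O1. Pd(OAc)2 (divalent palladium), an oxidant and carbon monoxide would convert the (E)-2-alkenylphenol (2R)-6-[(E)-2-{4-(tert-butyldimethylsilyloxy)-2-hydroxy-6-[(2R,3S)-3-(tert-butyldimethylsilyloxy)butan-2-yl]-3,5-dimethylphenyl}ethenyl]-2-methyl-2,3-dihydro-4H-pyran-4-one A6 into the bis(silyl) ether of the target, A7.
- Merits: two bonds form in one step, the reaction class is known for simple 2-alkenylphenols, and the disubstituted E-alkene of A6 is easier to obtain pure than the trisubstituted Z-alkene of 22. On both counts it is ahead of the chosen plan.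
- Weak points: A6 again needs the extra ortho oxygen, so 1 cannot be used without a further C–H oxidation and a differentiation of two phenols. The vinylic C3–H sits on an electron-poor dienone, and the C5'–H of ring C is a competing site. Divalent palladium can also cyclise the phenol onto the alkene to give benzofuran-type products. The step uses carbon monoxide late in the synthesis.
- Comparison: the chosen plan has fewer operations on the arene and no late palladium oxidation of a phenol–alkene pair, at the price of a key step that extends known anodic lactonisations to an acrylic acid.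

Key step: step 13

Assumption: (2R,3R)-2,3-epoxybutane (the trans isomer, 8) and allyl acetoacetate (16) are taken as purchasable.

## Steps

Step 1
Reactants: 1 4-hydroxy-3,5-dimethylbenzaldehyde
Product: 2 4-(methoxymethoxy)-3,5-dimethylbenzaldehyde
Conditions: MOMCl, i-Pr2NEt, CH2Cl2, 0 °C → rt
Reagents that add atoms: chloromethyl methyl ether, COCCl
Why: O-Alkylation of the phenol (methoxymethyl ether formation); the acetal-type ether resists organolithium reagents and is later removed together with the aldehyde acetal.

Step 2
Reactants: 2 4-(methoxymethoxy)-3,5-dimethylbenzaldehyde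
Product: 6 2-iodo-4-(methoxymethoxy)-3,5-dimethylbenzaldehyde, via lithium amino alkoxide 3 (not isolated), via ortho-lithiated amino alkoxide 4 (not isolated), via iodinated amino alkoxide 5 (not isolated)
Conditions: LiN(Me)CH2CH2NMe2 (from the diamine and n-BuLi), THF, −20 °C; n-BuLi (3 equiv), −20 °C; I2, −78 °C → rt; H2O
Reagents that add atoms: iodine, II
Why: Directed ortho-lithiation with in situ protection of the aldehyde as an α-amino alkoxide, then iodination; the chelating adduct directs n-BuLi to the adjacent ring position, the two such positions of 2 are equivalent, and aqueous work-up returns the aldehyde.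

Step 3
Reactants: 6 2-iodo-4-(methoxymethoxy)-3,5-dimethylbenzaldehyde
Product: 7 2-[2-iodo-4-(methoxymethoxy)-3,5-dimethylphenyl]-1,3-dioxolane
Conditions: (TMSOCH2)2, TMSOTf (cat.), CH2Cl2, −78 → −20 °C; pyridine quench
Reagents that add atoms: 1,2-bis(trimethylsilyloxy)ethane, C[Si](C)(C)OCCO[Si](C)(C)C
Why: Acetalisation by silyl transfer under TMSOTf catalysis forms the dioxolane at low temperature without cleaving the aryl methoxymethyl ether; the acetal masks the formyl group for step 4.

Step 4
Reactants: 7 2-[2-iodo-4-(methoxymethoxy)-3,5-dimethylphenyl]-1,3-dioxolane, 8 (2R,3R)-2,3-epoxybutane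
Product: 10 (2R,3R)-3-[6-(1,3-dioxolan-2-yl)-3-(methoxymethoxy)-2,4-dimethylphenyl]butan-2-ol, via aryllithium 9 (not isolated)
Conditions: n-BuLi, THF, −78 °C; then 8 (2 equiv), BF3·OEt2, −78 °C; aq. NaHCO3
Reagents that add atoms: none
Why: Iodine–lithium exchange followed by BF3-assisted SN2 opening of the epoxide by the aryllithium; attack anti to oxygen inverts the attacked carbon and sets the benzylic centre as R, the carbinol stays R, and the C2 symmetry of 8 means both carbons give the same product.

Step 5
Reactants: 10 (2R,3R)-3-[6-(1,3-dioxolan-2-yl)-3-(methoxymethoxy)-2,4-dimethylphenyl]butan-2-ol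
Product: 11 (2S,3R)-3-[6-(1,3-dioxolan-2-yl)-3-(methoxymethoxy)-2,4-dimethylphenyl]butan-2-yl acetate
Conditions: PPh3, DIAD, AcOH, toluene, 0 °C → rt
Reagents that add atoms: acetic acid, CC(=O)O
Why: Mitsunobu esterification; acetate displaces the alkoxyphosphonium group with inversion, which turns the carbinol from R to S (the anti relationship of the target) and installs the chain acetate in the same operation.

Step 6
Reactants: 11 (2S,3R)-3-[6-(1,3-dioxolan-2-yl)-3-(methoxymethoxy)-2,4-dimethylphenyl]butan-2-yl acetate
Product: 12 (2S,3R)-3-(6-formyl-3-hydroxy-2,4-dimethylphenyl)butan-2-yl acetate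
Conditions: aq. HCl (3 M), THF, 40 °C
Reagents that add atoms: water, O
Why: Acid-catalysed acetal hydrolysis removes the dioxolane and the phenolic methoxymethyl ether together while the secondary acetate is inert to dilute aqueous acid; with the chain oxygen acylated the aldehyde cannot close to a lactol.

Step 7
Reactants: 12 (2S,3R)-3-(6-formyl-3-hydroxy-2,4-dimethylphenyl)butan-2-yl acetate
Product: 13 (2S,3R)-3-(3-acetoxy-6-formyl-2,4-dimethylphenyl)butan-2-yl acetate
Conditions: Ac2O, pyridine, DMAP (cat.), CH2Cl2, 0 °C → rt
Reagents that add atoms: acetic anhydride, CC(=O)OC(C)=O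
Why: DMAP-catalysed O-acetylation of the hindered phenol; the aryl acetate lowers the electron density of ring A for step 13 and keeps the phenol out of the condensation.

Step 8
Reactants: 14 methyl (R)-3-hydroxybutanoate
Product: 15 methyl (R)-3-[(tert-butyldimethylsilyl)oxy]butanoate
Conditions: TBSCl, imidazole, DMF, rt
Reagents that add atoms: tert-butyldimethylsilyl chloride, CC(C)(C)[Si](C)(C)Cl
Why: Silyl ether formation masks the hydroxyl so that the ester can act as an acylating agent; the stereocentre is not touched.

Step 9
Reactants: 15 methyl (R)-3-[(tert-butyldimethylsilyl)oxy]butanoate, 16 allyl 3-oxobutanoate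
Product: 18 allyl (7R)-7-[(tert-butyldimethylsilyl)oxy]-3,5-dioxooctanoate, via acetoacetate dianion 17 (not isolated)
Conditions: 16 (2.2 equiv), NaH, THF, 0 °C; n-BuLi, 0 °C; then 15, −78 → 0 °C; cold 1 M HCl
Reagents that add atoms: none
Why: Claisen-type acylation of the γ-carbon of the β-keto ester dianion by the methyl ester; the dianion is used in excess because the diketo ester is deprotonated as it forms, and the silyloxy-bearing centre is not α to a carbonyl, so it cannot epimerise.

Step 10
Reactants: 18 allyl (7R)-7-[(tert-butyldimethylsilyl)oxy]-3,5-dioxooctanoate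
Product: 21 allyl 2-[(2R)-2-methyl-4-oxo-3,4-dihydro-2H-pyran-6-yl]acetate, via hydroxy diketo ester 19 (not isolated), via cyclic hemiketal 20 (not isolated)
Conditions: TFA, wet CH2Cl2, 0 °C → rt
Reagents that add atoms: none
Why: Acidic desilylation, 6-exo-trig hemiketalisation of the hydroxyl onto the C3 ketone and dehydration, the standard cyclodehydration of δ-hydroxy-β-diketones to dihydropyranones; the C–O bond at the stereocentre is never broken, so R is retained.

Step 11
Reactants: 13 (2S,3R)-3-(3-acetoxy-6-formyl-2,4-dimethylphenyl)butan-2-yl acetate, 21 allyl 2-[(2R)-2-methyl-4-oxo-3,4-dihydro-2H-pyran-6-yl]acetate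
Product: 22 allyl (Z)-3-{4-acetoxy-2-[(2R,3S)-3-acetoxybutan-2-yl]-3,5-dimethylphenyl}-2-[(2R)-2-methyl-4-oxo-3,4-dihydro-2H-pyran-6-yl]acrylate
Conditions: TiCl4, pyridine, THF/CH2Cl2, 0 °C → rt
Reagents that add atoms: none
Why: Knoevenagel condensation at the only doubly activated methylene of 21; the Z isomer, in which the pyranone stays coplanar with the new double bond and the ester twists beside the aryl group, is expected to predominate as it does for alkylidene β-keto esters.

Step 12
Reactants: 22 allyl (Z)-3-{4-acetoxy-2-[(2R,3S)-3-acetoxybutan-2-yl]-3,5-dimethylphenyl}-2-[(2R)-2-methyl-4-oxo-3,4-dihydro-2H-pyran-6-yl]acrylate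
Product: 23 (Z)-3-{4-acetoxy-2-[(2R,3S)-3-acetoxybutan-2-yl]-3,5-dimethylphenyl}-2-[(2R)-2-methyl-4-oxo-3,4-dihydro-2H-pyran-6-yl]acrylic acid
Conditions: Pd(PPh3)4 (5 mol%), PhNHMe, THF, rt
Reagents that add atoms: none
Why: Tsuji–Trost deallylation; zerovalent palladium ionises the allyl ester and N-methylaniline takes up the allyl group, releasing the acid under neutral conditions that leave both acetates, the vinylogous ester and the alkene geometry alone.

Step 13
Reactants: 23 (Z)-3-{4-acetoxy-2-[(2R,3S)-3-acetoxybutan-2-yl]-3,5-dimethylphenyl}-2-[(2R)-2-methyl-4-oxo-3,4-dihydro-2H-pyran-6-yl]acrylic acid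
Product: 24 (2S,3R)-3-{7-acetoxy-6,8-dimethyl-3-[(2R)-2-methyl-4-oxo-3,4-dihydro-2H-pyran-6-yl]-2-oxo-2H-chromen-5-yl}butan-2-yl acetate
Conditions: undivided cell, graphite anode, Pt cathode, constant current, n-Bu4NBF4, 2,4,6-collidine (cat.), MeCN/HFIP (4:1), rt
Reagents that add atoms: none
Why: Proposed new method: the carboxylate of 23, formed by the catalytic base and by cathodic proton reduction, is oxidised at the anode to an acyloxy radical (or the arene is oxidised and trapped by the carboxylate), whose oxygen attacks the only free ortho carbon C8a in a 6-endo-trig closure; a second one-electron oxidation and loss of the C8a proton restore the arene and complete lactone ring B, while hydrogen forms at the cathode. The closest known reaction type is the anodic dehydrogenative lactonisation of 2-arylbenzoic acids to benzocoumarins, and chemical or photochemical oxidants are known to close 3-arylacrylic acids to coumarins in the same sense. No stereocentre is formed, and the three existing ones lie outside the reacting π-system. The step needs ortho attack to beat 5-exo ipso attack at C4a and to beat decarboxylation. The acetoxy group para to C4a can neither stabilise nor release a spirodienone, a spiro radical would shift to the ortho position in any case, and acyloxy radicals on sp2 carbon lose CO2 slowly. The Z geometry fixed in steps 11 and 12 holds the carboxyl next to C8a, and the acetylated arene and the vinylogous ester are expected to be harder to oxidise than the carboxylate.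

Step 14
Reactants: 24 (2S,3R)-3-{7-acetoxy-6,8-dimethyl-3-[(2R)-2-methyl-4-oxo-3,4-dihydro-2H-pyran-6-yl]-2-oxo-2H-chromen-5-yl}butan-2-yl acetate
Product: 25 7-hydroxy-5-[(2R,3S)-3-hydroxybutan-2-yl]-6,8-dimethyl-3-[(2R)-2-methyl-4-oxo-3,4-dihydro-2H-pyran-6-yl]-2H-chromen-2-one
Conditions: K2CO3, MeOH, 0 °C → rt; then AcOH
Reagents that add atoms: none
Why: Base-catalysed transesterification (methanolysis) of both acetates; the phenoxide formed first deactivates the coumarin towards methoxide, and acidification re-closes any opened lactone because the C3=C4 bond is held cis.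

## Compound list

1 | 4-hydroxy-3,5-dimethylbenzaldehyde | Cc1cc(C=O)cc(C)c1O | starting material
2 | 4-(methoxymethoxy)-3,5-dimethylbenzaldehyde | COCOc1c(C)cc(C=O)cc1C | intermediate
3 | lithium {[2-(dimethylamino)ethyl](methyl)amino}[4-(methoxymethoxy)-3,5-dimethylphenyl]methanolate | COCOc1c(C)cc(C([O-])N(C)CCN(C)C)cc1C.[Li+] | intermediate
4 | lithium {[2-(dimethylamino)ethyl](methyl)amino}[2-lithio-4-(methoxymethoxy)-3,5-dimethylphenyl]methanolate | COCOc1c(C)cc(C([O-])N(C)CCN(C)C)c([Li])c1C.[Li+] | intermediate
5 | lithium {[2-(dimethylamino)ethyl](methyl)amino}[2-iodo-4-(methoxymethoxy)-3,5-dimethylphenyl]methanolate | COCOc1c(C)cc(C([O-])N(C)CCN(C)C)c(I)c1C.[Li+] | intermediate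
6 | 2-iodo-4-(methoxymethoxy)-3,5-dimethylbenzaldehyde | COCOc1c(C)cc(C=O)c(I)c1C | intermediate
7 | 2-[2-iodo-4-(methoxymethoxy)-3,5-dimethylphenyl]-1,3-dioxolane | COCOc1c(C)cc(C2OCCO2)c(I)c1C | intermediate
8 | (2R,3R)-2,3-epoxybutane (trans-2,3-dimethyloxirane) | C[C@H]1O[C@@H]1C | starting material
9 | [6-(1,3-dioxolan-2-yl)-3-(methoxymethoxy)-2,4-dimethylphenyl]lithium | COCOc1c(C)cc(C2OCCO2)c([Li])c1C | intermediate
10 | (2R,3R)-3-[6-(1,3-dioxolan-2-yl)-3-(methoxymethoxy)-2,4-dimethylphenyl]butan-2-ol | COCOc1c(C)cc(C2OCCO2)c([C@@H](C)[C@@H](C)O)c1C | intermediate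
11 | (2S,3R)-3-[6-(1,3-dioxolan-2-yl)-3-(methoxymethoxy)-2,4-dimethylphenyl]butan-2-yl acetate | COCOc1c(C)cc(C2OCCO2)c([C@@H](C)[C@H](C)OC(C)=O)c1C | intermediate
12 | (2S,3R)-3-(6-formyl-3-hydroxy-2,4-dimethylphenyl)butan-2-yl acetate | Oc1c(C)cc(C=O)c([C@@H](C)[C@H](C)OC(C)=O)c1C | intermediate
13 | (2S,3R)-3-(3-acetoxy-6-formyl-2,4-dimethylphenyl)butan-2-yl acetate, i.e. 4-acetoxy-2-[(2R,3S)-3-acetoxybutan-2-yl]-3,5-dimethylbenzaldehyde | CC(=O)Oc1c(C)cc(C=O)c([C@@H](C)[C@H](C)OC(C)=O)c1C | intermediate
14 | methyl (R)-3-hydroxybutanoate | C[C@@H](O)CC(=O)OC | starting material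
15 | methyl (R)-3-[(tert-butyldimethylsilyl)oxy]butanoate | C[C@@H](O[Si](C)(C)C(C)(C)C)CC(=O)OC | intermediate
16 | allyl 3-oxobutanoate (allyl acetoacetate) | C=CCOC(=O)CC(C)=O | starting material
17 | sodium lithium dianion of allyl 3-oxobutanoate | C=CCOC(=O)[CH-]C(=O)[CH2-].[Na+].[Li+] | intermediate
18 | allyl (7R)-7-[(tert-butyldimethylsilyl)oxy]-3,5-dioxooctanoate | C=CCOC(=O)CC(=O)CC(=O)C[C@@H](C)O[Si](C)(C)C(C)(C)C | intermediate
19 | allyl (7R)-7-hydroxy-3,5-dioxooctanoate | C=CCOC(=O)CC(=O)CC(=O)C[C@@H](C)O | intermediate
20 | allyl 2-[(6R)-2-hydroxy-6-methyl-4-oxooxan-2-yl]acetate | C=CCOC(=O)CC1(O)CC(=O)C[C@@H](C)O1 | intermediate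
21 | allyl 2-[(2R)-2-methyl-4-oxo-3,4-dihydro-2H-pyran-6-yl]acetate | C=CCOC(=O)CC1=CC(=O)C[C@@H](C)O1 | intermediate
22 | allyl (Z)-3-{4-acetoxy-2-[(2R,3S)-3-acetoxybutan-2-yl]-3,5-dimethylphenyl}-2-[(2R)-2-methyl-4-oxo-3,4-dihydro-2H-pyran-6-yl]acrylate | CC(=O)Oc1c(C)cc(/C=C(\C(=O)OCC=C)C2=CC(=O)C[C@@H](C)O2)c([C@@H](C)[C@H](C)OC(C)=O)c1C | intermediate
23 | (Z)-3-{4-acetoxy-2-[(2R,3S)-3-acetoxybutan-2-yl]-3,5-dimethylphenyl}-2-[(2R)-2-methyl-4-oxo-3,4-dihydro-2H-pyran-6-yl]acrylic acid | CC(=O)Oc1c(C)cc(/C=C(\C(=O)O)C2=CC(=O)C[C@@H](C)O2)c([C@@H](C)[C@H](C)OC(C)=O)c1C | intermediate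
24 | (2S,3R)-3-{7-acetoxy-6,8-dimethyl-3-[(2R)-2-methyl-4-oxo-3,4-dihydro-2H-pyran-6-yl]-2-oxo-2H-chromen-5-yl}butan-2-yl acetate | CC(=O)Oc1c(C)c2oc(=O)c(C3=CC(=O)C[C@@H](C)O3)cc2c([C@@H](C)[C@H](C)OC(C)=O)c1C | intermediate
25 | 7-hydroxy-5-[(2R,3S)-3-hydroxybutan-2-yl]-6,8-dimethyl-3-[(2R)-2-methyl-4-oxo-3,4-dihydro-2H-pyran-6-yl]-2H-chromen-2-one | Cc1c(O)c(C)c2oc(=O)c(C3=CC(=O)C[C@@H](C)O3)cc2c1[C@@H](C)[C@H](C)O | target

## Step count and risks

Total step count: 14. Longest linear sequence: 11 steps (steps 1–7 and 11–14); steps 8–10 build the pyranone fragment.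

**Step 13 (key step, proposed new method).**
- What may go wrong: the anode may oxidise the styrene-type π-system or the product instead of the carboxylate, the acyloxy radical may lose CO2 or abstract a benzylic hydrogen, or the enone may be reduced at the cathode, so that material is consumed without ring closure.
- Fallback (known chemistry): it sets out from 13 and returns at 24. Pd(OAc)2-catalysed ortho C–H hydroxylation through a transient imine directing group (an anthranilic acid, an N-fluoropyridinium oxidant, TsOH as oxygen source) should give 4-acetoxy-2-[(2R,3S)-3-acetoxybutan-2-yl]-6-hydroxy-3,5-dimethylbenzaldehyde F1. Knoevenagel condensation of F1 with 21 (piperidinium acetate, EtOH) then closes the lactone by acyl transfer from the allyl ester, whatever the geometry of the first-formed alkene, and gives 24.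

**Step 4.**
- What may go wrong: substitution at the secondary epoxide carbon may be too slow for the doubly ortho-substituted aryllithium, so that protonation of 9 and Lewis-acid rearrangement of 8 take over.
- Fallback: it sets out from 7 and returns at 11, bypassing 10 and step 5, by making the aryl–carbon bond at an sp2 carbon. Suzuki–Miyaura coupling of 7 with the lactate-derived (S)-tert-butyldimethyl{[3-(4,4,5,5-tetramethyl-1,3,2-dioxaborolan-2-yl)but-3-en-2-yl]oxy}silane F2 (Pd(OAc)2, SPhos, K3PO4) should give tert-butyl{[(2S)-3-[6-(1,3-dioxolan-2-yl)-3-(methoxymethoxy)-2,4-dimethylphenyl]but-3-en-2-yl]oxy}dimethylsilane F3. n-Bu4NF frees (2S)-3-[6-(1,3-dioxolan-2-yl)-3-(methoxymethoxy)-2,4-dimethylphenyl]but-3-en-2-ol F4. Hydroxyl-directed hydrogenation with [Rh(nbd)(dppb)]BF4 is expected to set the benzylic centre anti to the carbinol. The catalyst is bound by the hydroxyl in the conformer whose carbinol hydrogen is turned towards the aryl group to minimise allylic strain. The product is (2S,3R)-3-[6-(1,3-dioxolan-2-yl)-3-(methoxymethoxy)-2,4-dimethylphenyl]butan-2-ol F5. Acetylation (Ac2O, pyridine, DMAP) leads to 11.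

**Step 5.**
- What may go wrong: the activated alcohol may eliminate, or acylation may occur with retention, because backside attack at the carbinol next to the branched, doubly ortho-substituted benzylic carbon is slow.
- Fallback: it sets out from 10 and returns at 11 without any substitution at carbon. Dess–Martin oxidation (NaHCO3-buffered, so that the benzylic centre does not epimerise) should give (3R)-3-[6-(1,3-dioxolan-2-yl)-3-(methoxymethoxy)-2,4-dimethylphenyl]butan-2-one F6. Reduction with LiBH(s-Bu)3 at −78 °C under Felkin–Anh control (hydride anti to the aryl group) should then give (2S,3R)-3-[6-(1,3-dioxolan-2-yl)-3-(methoxymethoxy)-2,4-dimethylphenyl]butan-2-ol F5, the alcohol on which the detour for step 4 also converges. Acetylation (Ac2O, pyridine, DMAP) gives 11.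

**Step 11.**
- What may go wrong: the condensation with the ortho-branched aldehyde may be incomplete, or elimination from the titanium aldolate under kinetic control may give mainly the E isomer, which cannot cyclise.
- Fallback: it sets out from 13 and 21 and returns at 22 by separating bond formation from elimination. Aldol addition of the lithium enolate of 21 (LiN(SiMe3)2, THF, −78 °C) to 13 should give allyl 3-{4-acetoxy-2-[(2R,3S)-3-acetoxybutan-2-yl]-3,5-dimethylphenyl}-3-hydroxy-2-[(2R)-2-methyl-4-oxo-3,4-dihydro-2H-pyran-6-yl]propanoate F7. Mesylation (MsCl, Et3N) gives allyl 3-{4-acetoxy-2-[(2R,3S)-3-acetoxybutan-2-yl]-3,5-dimethylphenyl}-3-(methanesulfonyloxy)-2-[(2R)-2-methyl-4-oxo-3,4-dihydro-2H-pyran-6-yl]propanoate F8. E1cB elimination with DBU, under which the doubly activated alkene can equilibrate, leads to 22.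

**Step 14.**
- What may go wrong: methanolysis of the hindered secondary acetate may be slow, and prolonged exposure to base may open ring C (loss of configuration at C2') or add methoxide at C4.
- Fallback: it sets out from 24 and returns at 25 without any alkoxide base. NH4OAc in aqueous MeOH removes only the aryl acetate and should give (2S,3R)-3-{7-hydroxy-6,8-dimethyl-3-[(2R)-2-methyl-4-oxo-3,4-dihydro-2H-pyran-6-yl]-2-oxo-2H-chromen-5-yl}butan-2-yl acetate F9. Acid-catalysed transesterification (HCl generated from AcCl in MeOH) then cleaves the secondary acetate to give 25.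

## Further compounds

F1 | step 13 | 4-acetoxy-2-[(2R,3S)-3-acetoxybutan-2-yl]-6-hydroxy-3,5-dimethylbenzaldehyde | CC(=O)Oc1c(C)c(O)c(C=O)c([C@@H](C)[C@H](C)OC(C)=O)c1C
F2 | step 4 | (S)-tert-butyldimethyl{[3-(4,4,5,5-tetramethyl-1,3,2-dioxaborolan-2-yl)but-3-en-2-yl]oxy}silane | C=C(B1OC(C)(C)C(C)(C)O1)[C@H](C)O[Si](C)(C)C(C)(C)C
F3 | step 4 | tert-butyl{[(2S)-3-[6-(1,3-dioxolan-2-yl)-3-(methoxymethoxy)-2,4-dimethylphenyl]but-3-en-2-yl]oxy}dimethylsilane | COCOc1c(C)cc(C2OCCO2)c(C(=C)[C@H](C)O[Si](C)(C)C(C)(C)C)c1C
F4 | step 4 | (2S)-3-[6-(1,3-dioxolan-2-yl)-3-(methoxymethoxy)-2,4-dimethylphenyl]but-3-en-2-ol | COCOc1c(C)cc(C2OCCO2)c(C(=C)[C@H](C)O)c1C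
F5 | step 4 | (2S,3R)-3-[6-(1,3-dioxolan-2-yl)-3-(methoxymethoxy)-2,4-dimethylphenyl]butan-2-ol | COCOc1c(C)cc(C2OCCO2)c([C@@H](C)[C@H](C)O)c1C
F6 | step 5 | (3R)-3-[6-(1,3-dioxolan-2-yl)-3-(methoxymethoxy)-2,4-dimethylphenyl]butan-2-one | COCOc1c(C)cc(C2OCCO2)c([C@@H](C)C(C)=O)c1C
F7 | step 11 | allyl 3-{4-acetoxy-2-[(2R,3S)-3-acetoxybutan-2-yl]-3,5-dimethylphenyl}-3-hydroxy-2-[(2R)-2-methyl-4-oxo-3,4-dihydro-2H-pyran-6-yl]propanoate (mixture at C2 and C3) | CC(=O)Oc1c(C)cc(C(O)C(C(=O)OCC=C)C2=CC(=O)C[C@@H](C)O2)c([C@@H](C)[C@H](C)OC(C)=O)c1C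
F8 | step 11 | allyl 3-{4-acetoxy-2-[(2R,3S)-3-acetoxybutan-2-yl]-3,5-dimethylphenyl}-3-(methanesulfonyloxy)-2-[(2R)-2-methyl-4-oxo-3,4-dihydro-2H-pyran-6-yl]propanoate (mixture at C2 and C3) | CC(=O)Oc1c(C)cc(C(OS(C)(=O)=O)C(C(=O)OCC=C)C2=CC(=O)C[C@@H](C)O2)c([C@@H](C)[C@H](C)OC(C)=O)c1C
F9 | step 14 | (2S,3R)-3-{7-hydroxy-6,8-dimethyl-3-[(2R)-2-methyl-4-oxo-3,4-dihydro-2H-pyran-6-yl]-2-oxo-2H-chromen-5-yl}butan-2-yl acetate | Cc1c(O)c(C)c2oc(=O)c(C3=CC(=O)C[C@@H](C)O3)cc2c1[C@@H](C)[C@H](C)OC(C)=O
A1 | alternative 1 | 1-methoxy-2-methyl-1,3-bis(trimethylsilyloxy)penta-1,3-diene | COC(O[Si](C)(C)C)=C(C)C(O[Si](C)(C)C)=CC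
A2 | alternative 1 | methyl (4R,5S)-5-(tert-butyldimethylsilyloxy)-4-methylhex-2-ynoate | COC(=O)C#C[C@@H](C)[C@H](C)O[Si](C)(C)C(C)(C)C
A3 | alternative 1 | methyl 2,4-dihydroxy-3,5-dimethyl-6-[(2R,3S)-3-(tert-butyldimethylsilyloxy)butan-2-yl]benzoate | COC(=O)c1c(O)c(C)c(O)c(C)c1[C@@H](C)[C@H](C)O[Si](C)(C)C(C)(C)C
A4 | alternative 2 | 6-[(6S,7S)-7-(tert-butyldimethylsilyloxy)-4,6-dimethyl-3,5-dioxooctan-2-yl]-2,2-dimethyl-4H-1,3-dioxin-4-one | CC1(C)OC(=O)C=C(O1)C(C)C(=O)C(C)C(=O)[C@@H](C)[C@H](C)O[Si](C)(C)C(C)(C)C
A5 | alternative 2 | 7-hydroxy-2,2,6,8-tetramethyl-5-[(2R,3S)-3-(tert-butyldimethylsilyloxy)butan-2-yl]-4H-1,3-benzodioxin-4-one | CC1(C)OC(=O)c2c(O1)c(C)c(O)c(C)c2[C@@H](C)[C@H](C)O[Si](C)(C)C(C)(C)C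
A6 | alternative 3 | (2R)-6-[(E)-2-{4-(tert-butyldimethylsilyloxy)-2-hydroxy-6-[(2R,3S)-3-(tert-butyldimethylsilyloxy)butan-2-yl]-3,5-dimethylphenyl}ethenyl]-2-methyl-2,3-dihydro-4H-pyran-4-one | Cc1c(O[Si](C)(C)C(C)(C)C)c(C)c(O)c(/C=C/C2=CC(=O)C[C@@H](C)O2)c1[C@@H](C)[C@H](C)O[Si](C)(C)C(C)(C)C
A7 | alternative 3 | 7-(tert-butyldimethylsilyloxy)-5-[(2R,3S)-3-(tert-butyldimethylsilyloxy)butan-2-yl]-6,8-dimethyl-3-[(2R)-2-methyl-4-oxo-3,4-dihydro-2H-pyran-6-yl]-2H-chromen-2-one | Cc1c(O[Si](C)(C)C(C)(C)C)c(C)c2oc(=O)c(C3=CC(=O)C[C@@H](C)O3)cc2c1[C@@H](C)[C@H](C)O[Si](C)(C)C(C)(C)C
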